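**Plan**

1. Cuts: the ester C15–O–C(=O) between the two halves; both C11–O ether bonds, each read as the oxa-Michael adduct of a 12-nordrim-9(11)-en-8-one and the C2′–OH of one (2′R,3′S)-isocitrate triester; C8=C12 of both halves (ketone methylenation); in the 15-oxygenated half the C4–C5 bond of ring A (retro-semipinacol), then the C3–C5 bond of a five-membered pre-ring (acyloin), back to 2-methylcyclohexane-1,3-dione and acrolein.
2. Enabling feature: in ring A of the 15-oxygenated drimane, C4 is quaternary, carries CH3 and the oxygenated carbon C15, and lies between C3 (a CH2 that can be a transient ketone) and ring-fusion carbon C5. A 3-oxo-4-methyl-4-hydroxymethyl unit is the product of an α-hydroxy-epoxide 1,2-shift, so ring A (C1–C2–C3–C4–C5–C10) is grown from the cyclopentane C1–C2–C3–C5–C10 by inserting C4 between C3 and C5.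
3. Forward order, lower half: ring B (the dione) → five-membered carbocycle (desymmetrizing benzoin, dehydration) → six-membered ring A (ring expansion) → C5–H and C3 deoxygenation → C8 enone → ether → C8=CH2. Upper half: (+)-albicanol through the same enone, ether and methylenation sequence. Then ester union and release of the three acids.
4. Stereochemistry: C10 from the catalyst-controlled benzoin desymmetrization; C4 from the ligand-controlled epoxide through the invertive shift; C5 from hydroxyl-directed hydrogenation; C9 of both halves from equilibration α to the C8 ketone; C2′ from (R)-malic acid and C3′ from the anti-selective Frater–Seebach alkylation; C5, C9, C10 of the upper half from (+)-albicanol.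

Key step: step 15

Remarks: drimane numbering is used for both halves and their precursors (C11 on C9, C12 on C8, C15 = the oxygenated carbon on C4 of the lower half; β = face of the C10 methyl). Isocitrate carbons are primed (C1′ = ester carbon on the ether carbon C2′, C3′ bears the central carboxyl, C5′ = terminal carboxyl). Assumption: (+)-albicanol is bought as a catalogue natural product.

**Isocitrate partner**

Step 1
Reactants: 1 (R)-malic acid
Product: 3 (R)-malic acid 1-methyl ester, via trifluoroacetyl anhydride 2 (not isolated)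
Conditions: (CF3CO)2O, 0 °C to rt; evaporate; MeOH, rt
Reagents that add atoms: methanol, CO
Why: Malic acid forms the O-trifluoroacetyl cyclic anhydride, which methanol opens at the more electrophilic carbonyl next to the acyloxy carbon (regioselective anhydride alcoholysis) and then de-trifluoroacetylates; C2′ is not touched.

Step 2
Reactants: 3 (R)-malic acid 1-methyl ester
Product: 4 4-allyl 1-methyl (R)-malate
Conditions: allyl bromide, KHCO3, DMF, rt
Reagents that add atoms: allyl bromide, C=CCBr
Why: Carboxylate SN2 alkylation under bicarbonate leaves the secondary alcohol free and installs an ester that Pd(0) can later remove beside tert-butyl and methyl esters.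

Step 3
Reactants: 4 4-allyl 1-methyl (R)-malate
Product: 5 (2′R,3′S)-isocitrate triester (C1′ methyl; C3′-carboxyl allyl; C5′ tert-butyl; free C2′–OH)
Conditions: LiHMDS (2.2 equiv), THF, −78 °C; BrCH2CO2t-Bu, −78 to −30 °C
Reagents that add atoms: tert-butyl bromoacetate, CC(C)(C)OC(=O)CBr
Why: Frater–Seebach alkylation: the chelated lithium alkoxide–enolate dianion is alkylated anti to the alkoxide, which sets C3′ (S) relative to C2′ (R), the threo isocitrate; the tert-butyl ester on C5′ keeps the γ-hydroxy ester from lactonising.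

**Upper half**

Step 4
Reactants: 6 (+)-albicanol
Product: 7 11-hydroxy-12-nordriman-8-one
Conditions: O3, CH2Cl2/MeOH, −78 °C; Me2S
Reagents that add atoms: ozone, [O-][O+]=O
Why: Ozonolysis of the only alkene with reductive work-up gives the C8 ketone; C9 keeps its equatorial CH2OH.

Step 5
Reactants: 7 11-hydroxy-12-nordriman-8-one
Product: 9 12-nordrim-9(11)-en-8-one, via mesylate 8 (not isolated)
Conditions: MsCl, Et3N, CH2Cl2, 0 °C; DBU, rt
Reagents that add atoms: none
Why: Mesylation and E1cB elimination of the β-mesyloxy ketone give the exocyclic enone, which turns the hindered C11 into an unhindered electrophilic CH2.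

Step 6
Reactants: 9 12-nordrim-9(11)-en-8-one; 5 isocitrate triester
Product: 10 8-oxo-12-nordriman-11-yl ether of 5 (9β-CH2O, 9α-H)
Conditions: PBu3 (20 mol%), 9 (1.5 equiv), MeCN (1 M), rt
Reagents that add atoms: none
Why: Phosphine-catalysed oxa-Michael addition: the phosphonium enolate from 9 deprotonates the C2′–OH of 5 and the alkoxide adds to C11; protonation at C9 under equilibrating conditions should give the equatorial 9β-CH2O epimer, so the ether forms without SN2 at C11 or C2′.

Step 7
Reactants: 10 keto ether
Product: 11 albicanyl ether of 5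
Conditions: Zn, CH2Br2, TiCl4 (pre-formed Lombardo reagent), THF/CH2Cl2, 0 °C to rt
Reagents that add atoms: dibromomethane, BrCBr
Why: Lombardo methylenation is non-basic, so C8=C12 is installed without epimerising C9, without β-elimination of the alkoxy group and without attack on the esters.

Step 8
Reactants: 11 albicanyl ether of 5
Product: 12 upper-half acid (C3′-CO2H free)
Conditions: Pd(PPh3)4 (5 mol%), morpholine, THF, rt
Reagents that add atoms: none
Why: Pd(0) ionises only the allyl ester (Tsuji–Trost deallylation, morpholine as allyl acceptor) under neutral conditions that spare the exocyclic alkene and the other esters.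

**Lower half**

Step 9
Reactants: 13 2-methylcyclohexane-1,3-dione; 14 acrolein
Product: 15 3-(1-methyl-2,6-dioxocyclohexyl)propanal
Conditions: H2O, rt
Reagents that add atoms: none
Why: Michael addition of the cyclic 1,3-dione to acrolein gives the 2,2-disubstituted dione with the three-carbon aldehyde arm (C1–C3).

Step 10
Reactants: 15 3-(1-methyl-2,6-dioxocyclohexyl)propanal
Product: 16 (3aS,7aR)-7a-hydroxy-3a-methylhexahydro-1H-indene-1,4(2H)-dione
Conditions: chiral aminoindanol-derived N-C6F5 triazolium tetrafluoroborate (10 mol%, antipode giving the 10S series), Et3N (10 mol%), toluene, rt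
Reagents that add atoms: none
Why: Intramolecular crossed benzoin reaction: the Breslow intermediate of the aldehyde adds to one of the two enantiotopic ring carbonyls, the chiral carbene choosing the carbonyl and hence the configuration of quaternary C10, while the short tether enforces the cis fusion (5β-OH).

Step 11
Reactants: 16 acyloin
Product: 17 (S)-3a-methyl-2,3,5,6-tetrahydro-1H-indene-1,4(3aH)-dione
Conditions: SOCl2, pyridine, CH2Cl2, −20 °C to rt
Reagents that add atoms: none
Why: The tertiary α-ketol is dehydrated through its chlorosulfite towards C6, the only carbon with β-hydrogens, giving the C3(=O)–C5=C6 enone and making C5 an sp2 carbon with high migratory aptitude.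

Step 12
Reactants: 17 enedione
Product: 18 C9 ethylene ketal of 17
Conditions: ethylene glycol, PPTS, benzene, reflux (Dean–Stark)
Reagents that add atoms: ethylene glycol, OCCO
Why: The saturated C9 ketone is ketalised in preference to the conjugated C3 carbonyl (standard chemoselective dioxolane formation), which reserves C3 for the nucleophile.

Step 13
Reactants: 18 ketal enone
Product: 19 tertiary allylic alcohol (3β-OH, 3α-isopropenyl)
Conditions: isopropenylmagnesium bromide, CeCl3, THF, −78 °C
Reagents that add atoms: isopropenylmagnesium bromide, CC(=C)[Mg]Br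
Why: The organocerium reagent adds 1,2 to the enone carbonyl, expected from the α-face away from the C10 methyl; the C3 configuration has no bearing on C4 because C3 becomes sp2 in step 15.

Step 14
Reactants: 19 tertiary allylic alcohol
Product: 20 α-hydroxy epoxide (oxirane carbon C4 S; oxirane CH2 = C15)
Conditions: Hf(Ot-Bu)4 (10 mol%), chiral bis-hydroxamic acid ligand (12 mol%), cumene hydroperoxide, toluene, 0 °C
Reagents that add atoms: cumene hydroperoxide, CC(C)(OO)c1ccccc1
Why: Hydroxyl-directed, ligand-controlled epoxidation of a tertiary allylic alcohol: the unhindered isopropenyl group should react, since the C5=C6 alkene is screened on the hydroxyl-bearing β-face by the C10 methyl, and the ligand antipode is chosen so that C4 is S.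

Step 15
Reactants: 20 α-hydroxy epoxide
Product: 21 ring-expanded β-hydroxy ketone (3-oxo; 4β-CH3; 4α-CH2OH; C5=C6; C9 dioxolane)
Conditions: ZnBr2 (1.5 equiv), CH2Cl2, 0 °C to rt
Reagents that add atoms: none
Why: ZnBr2 activates the oxirane of the α-hydroxy epoxide; the C4–O bond opens at the tertiary carbon while the alkenyl carbon C5 shifts from C3 to C4 antiperiplanar to the leaving oxygen and C3–OH collapses to the ketone, i.e. a type III semipinacol rearrangement, the closest known reaction type being the Lewis-acid ring expansion of 1-(oxiranyl)cycloalkanols to 2-hydroxymethyl cycloalkanones. Ring A (C1–C2–C3–C4–C5–C10) is thereby formed from the cyclopentane C1–C2–C3–C5–C10 by one-carbon ring expansion, the new C4–C5 bond arising by a suprafacial 1,2-shift as C3–C5 breaks and not by a cyclisation onto a chain end. The single new stereocentre, quaternary C4, is controlled by the oxirane carbon: migration with inversion should convert the (S)-epoxide into 4β-CH3/4α-CH2OH, whatever the configuration of C3, which becomes sp2. The step needs migration of C5 in preference to C2 and epoxide opening in preference to ionisation of the bis-allylic C3–OH or retro-aldol loss of formaldehyde; the sp2 carbon C5 is the better migrating group, the 2,2-disubstituted oxirane is the most easily ionised site under a mild chelating Lewis acid at 0 °C, and the C9 dioxolane should be inert to ZnBr2.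

Step 16
Reactants: 21 ring-expanded β-hydroxy ketone
Product: 22 trans-fused hydroxy ketone (5α-H)
Conditions: [Ir(cod)(PCy3)(py)]PF6 (5 mol%), H2 (1 atm), CH2Cl2, rt
Reagents that add atoms: none
Why: Hydroxyl-directed hydrogenation: the 4α-CH2OH binds the cationic iridium catalyst and delivers H2 to the α-face of the hindered C5=C6 alkene, which sets 5α-H and the trans-decalin.

Step 17
Reactants: 22 trans-fused hydroxy ketone
Product: 23 15-O-TIPS ether of 22
Conditions: TIPSOTf, 2,6-lutidine, CH2Cl2, −78 to 0 °C
Reagents that add atoms: triisopropylsilyl triflate, CC(C)[Si](OS(=O)(=O)C(F)(F)F)(C(C)C)C(C)C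
Why: Silylation of the neopentyl primary alcohol gives an ether that is robust to the strongly basic and the acidic steps that follow.

Step 18
Reactants: 23 TIPS ether ketone
Product: 25 3-deoxo TIPS ether ketal, via N-silyl hydrazone 24 (not isolated)
Conditions: TBSNHNHTBS, Sc(OTf)3 (1 mol%), CHCl3, 55 °C; then KOt-Bu, t-BuOH, DMSO, 100 °C
Reagents that add atoms: none
Why: Wolff–Kishner reduction through the N-silyl hydrazone removes the C3 carbonyl that served the ring expansion; neither C2 nor quaternary C4 is epimerisable and the β-silyloxy group cannot undergo retro-aldol cleavage.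

Step 19
Reactants: 25 3-deoxo TIPS ether ketal
Product: 26 C9 ketone
Conditions: 1 M HCl, THF, rt
Reagents that add atoms: water, O
Why: Acidic hydrolysis of the dioxolane frees the C9 ketone; the TIPS ether tolerates dilute acid.

Step 20
Reactants: 26 C9 ketone
Product: 27 9-methylene compound (C11 installed)
Conditions: Ph3PCH3Br, KOt-Bu, toluene, 90 °C
Reagents that add atoms: methyltriphenylphosphonium bromide, C[P+](c1ccccc1)(c1ccccc1)c1ccccc1.[Br-]
Why: Wittig methylenation under forcing conditions converts the hindered C9 ketone into the exocyclic methylene; the only enolisable α-carbon (C8) is not a stereocentre.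

Step 21
Reactants: 27 9-methylene compound
Product: 29 15-O-TIPS-12-nordrim-9(11)-en-8-one, via allylic alcohol 28 (not isolated)
Conditions: SeO2 (0.3 equiv), t-BuOOH, CH2Cl2, rt; then Dess–Martin periodinane, NaHCO3, CH2Cl2, 0 °C
Reagents that add atoms: tert-butyl hydroperoxide, CC(C)(C)OO (oxygen relayed by catalytic selenium dioxide, O=[Se]=O)
Why: Allylic oxidation (ene reaction then [2,3]-shift) can occur only at C8, the one allylic carbon with hydrogens, and Dess–Martin oxidation of the epimeric alcohols gives the exocyclic enone.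

Step 22
Reactants: 29 lower-half enone; 5 isocitrate triester
Product: 30 lower-half keto ether (9β-CH2O, 9α-H)
Conditions: PBu3 (20 mol%), 5 (2 equiv), MeCN (1 M), rt
Reagents that add atoms: none
Why: Same phosphine-catalysed oxa-Michael addition as in step 6, with 5 in excess; C9 is set by protonation and equilibration to the equatorial epimer.

Step 23
Reactants: 30 lower-half keto ether
Product: 31 TIPS-protected lower half (C8=C12)
Conditions: Zn, CH2Br2, TiCl4 (pre-formed Lombardo reagent), THF/CH2Cl2, 0 °C to rt
Reagents that add atoms: dibromomethane, BrCBr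
Why: Non-basic Lombardo methylenation installs C8=C12 without epimerising C9 or eliminating the β-alkoxy group.

Step 24
Reactants: 31 TIPS-protected lower half
Product: 32 lower-half alcohol (free C15–OH)
Conditions: HF·pyridine, pyridine, THF, 0 °C to rt
Reagents that add atoms: none
Why: Buffered fluoride cleaves the silyl ether and leaves the esters, the ether and the exocyclic alkene untouched.

**Union and deprotection**

Step 25
Reactants: 12 upper-half acid; 32 lower-half alcohol
Product: 33 protected dimer (C3′ ester to C15)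
Conditions: 2-methyl-6-nitrobenzoic anhydride, DMAP, Et3N, CH2Cl2, rt
Reagents that add atoms: none
Why: Shiina esterification: the mixed anhydride of 12 acylates the hindered neopentyl C15–OH under DMAP catalysis at room temperature, mild enough to limit epimerisation at C3′.

Step 26
Reactants: 33 protected dimer
Product: 34 mono-acid (lower-half C3′-CO2H free)
Conditions: Pd(PPh3)4 (5 mol%), morpholine, THF, rt
Reagents that add atoms: none
Why: Pd(0)-catalysed deallylation frees the C3′ carboxyl of the lower half under neutral conditions.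

Step 27
Reactants: 34 mono-acid
Product: 35 CNP0420141.2
Conditions: TMSOTf, 2,6-lutidine, CH2Cl2, 0 °C; aqueous work-up (pH 4)
Reagents that add atoms: none
Why: The two tert-butyl esters are converted into silyl esters with loss of isobutene in the absence of free protic acid, so the acid-labile exocyclic alkenes and the methyl esters should survive; aqueous work-up gives the tri-acid.

**Compound list**

1 | (R)-malic acid | O[C@H](CC(=O)O)C(=O)O | starting material
2 | (R)-2-(trifluoroacetoxy)succinic anhydride | O=C1C[C@@H](OC(=O)C(F)(F)F)C(=O)O1 | intermediate (not isolated)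
3 | (R)-malic acid 1-methyl ester | O[C@@H](C(=O)OC)CC(=O)O | intermediate
4 | 4-allyl 1-methyl (R)-malate | O[C@@H](C(=O)OC)CC(=O)OCC=C | intermediate
5 | (2′R,3′S)-isocitrate triester: C1′ methyl, C3′-carboxyl allyl, C5′ tert-butyl, free C2′–OH | O[C@@H](C(=O)OC)[C@H](CC(=O)OC(C)(C)C)C(=O)OCC=C | intermediate
6 | (+)-albicanol | C=C1CC[C@H]2C(C)(C)CCC[C@]2(C)[C@H]1CO | starting material
7 | 11-hydroxy-12-nordriman-8-one | O=C1CC[C@H]2C(C)(C)CCC[C@]2(C)[C@H]1CO | intermediate
8 | 11-mesylate of 7 | O=C1CC[C@H]2C(C)(C)CCC[C@]2(C)[C@H]1COS(C)(=O)=O | intermediate (not isolated)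
9 | 12-nordrim-9(11)-en-8-one | O=C1CC[C@H]2C(C)(C)CCC[C@]2(C)C1=C | intermediate
10 | 8-oxo-12-nordriman-11-yl ether of 5 (9α-H) | O=C1CC[C@H]2C(C)(C)CCC[C@]2(C)[C@H]1CO[C@@H](C(=O)OC)[C@H](CC(=O)OC(C)(C)C)C(=O)OCC=C | intermediate
11 | albicanyl ether of 5 | C=C1CC[C@H]2C(C)(C)CCC[C@]2(C)[C@H]1CO[C@@H](C(=O)OC)[C@H](CC(=O)OC(C)(C)C)C(=O)OCC=C | intermediate
12 | upper-half acid (C3′-CO2H free; C1′ methyl and C5′ tert-butyl esters) | C=C1CC[C@H]2C(C)(C)CCC[C@]2(C)[C@H]1CO[C@@H](C(=O)OC)[C@H](CC(=O)OC(C)(C)C)C(=O)O | intermediate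
13 | 2-methylcyclohexane-1,3-dione | CC1C(=O)CCCC1=O | starting material
14 | acrolein | C=CC=O | starting material
15 | 3-(1-methyl-2,6-dioxocyclohexyl)propanal | CC1(CCC=O)C(=O)CCCC1=O | intermediate
16 | (3aS,7aR)-7a-hydroxy-3a-methylhexahydro-1H-indene-1,4(2H)-dione (cis-fused; 5β-OH, 10β-CH3) | C[C@]12CCC(=O)[C@@]1(O)CCCC2=O | intermediate
17 | (S)-3a-methyl-2,3,5,6-tetrahydro-1H-indene-1,4(3aH)-dione (C3 ketone conjugated to C5=C6; C9 ketone) | C[C@]12CCC(=O)C1=CCCC2=O | intermediate
18 | C9 ethylene ketal of 17 | C[C@]12CCC(=O)C1=CCCC23OCCO3 | intermediate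
19 | tertiary allylic alcohol (3β-OH, 3α-isopropenyl, C5=C6, C9 dioxolane) | CC(=C)[C@]1(O)CC[C@@]2(C)C1=CCCC23OCCO3 | intermediate
20 | α-hydroxy epoxide (oxirane carbon C4 S, oxirane CH2 = C15) | C[C@]1(CO1)[C@]2(O)CC[C@@]3(C)C2=CCCC34OCCO4 | intermediate
21 | ring-expanded β-hydroxy ketone (3-oxo, 4β-CH3, 4α-CH2OH, C5=C6, 10β-CH3, C9 dioxolane) | OC[C@]1(C)C(=O)CC[C@@]2(C)C1=CCCC23OCCO3 | intermediate
22 | trans-fused hydroxy ketone (5α-H) | OC[C@]1(C)C(=O)CC[C@@]2(C)[C@H]1CCCC23OCCO3 | intermediate
23 | 15-O-TIPS ether of 22 | CC(C)[Si](C(C)C)(C(C)C)OC[C@]1(C)C(=O)CC[C@@]2(C)[C@H]1CCCC23OCCO3 | intermediate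
24 | N-(tert-butyldimethylsilyl)hydrazone of 23 | CC(C)[Si](C(C)C)(C(C)C)OC[C@]1(C)C(=NN[Si](C)(C)C(C)(C)C)CC[C@@]2(C)[C@H]1CCCC23OCCO3 | intermediate (not isolated)
25 | 3-deoxo TIPS ether ketal | CC(C)[Si](C(C)C)(C(C)C)OC[C@]1(C)CCC[C@@]2(C)[C@H]1CCCC23OCCO3 | intermediate
26 | C9 ketone | CC(C)[Si](C(C)C)(C(C)C)OC[C@]1(C)CCC[C@@]2(C)[C@H]1CCCC2=O | intermediate
27 | 9-methylene compound (exocyclic C11) | CC(C)[Si](C(C)C)(C(C)C)OC[C@]1(C)CCC[C@@]2(C)[C@H]1CCCC2=C | intermediate
28 | C8 allylic alcohol (both C8 epimers; centre destroyed in the same step) | CC(C)[Si](C(C)C)(C(C)C)OC[C@]1(C)CCC[C@@]2(C)[C@H]1CCC(O)C2=C | intermediate (not isolated)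
29 | 15-O-TIPS-12-nordrim-9(11)-en-8-one | CC(C)[Si](C(C)C)(C(C)C)OC[C@]1(C)CCC[C@@]2(C)[C@H]1CCC(=O)C2=C | intermediate
30 | lower-half keto ether (8-oxo, 9α-H, ether of 5 at C11) | CC(C)[Si](C(C)C)(C(C)C)OC[C@]1(C)CCC[C@@]2(C)[C@H]1CCC(=O)[C@@H]2CO[C@@H](C(=O)OC)[C@H](CC(=O)OC(C)(C)C)C(=O)OCC=C | intermediate
31 | TIPS-protected lower half (C8=C12) | CC(C)[Si](C(C)C)(C(C)C)OC[C@]1(C)CCC[C@@]2(C)[C@H]1CCC(=C)[C@@H]2CO[C@@H](C(=O)OC)[C@H](CC(=O)OC(C)(C)C)C(=O)OCC=C | intermediate
32 | lower-half alcohol (free C15–OH) | OC[C@]1(C)CCC[C@@]2(C)[C@H]1CCC(=C)[C@@H]2CO[C@@H](C(=O)OC)[C@H](CC(=O)OC(C)(C)C)C(=O)OCC=C | intermediate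
33 | protected dimer (two methyl, two tert-butyl, one allyl ester) | C=C1CC[C@H]2C(C)(C)CCC[C@]2(C)[C@H]1CO[C@@H](C(=O)OC)[C@H](CC(=O)OC(C)(C)C)C(=O)OC[C@]1(C)CCC[C@@]2(C)[C@H]1CCC(=C)[C@@H]2CO[C@@H](C(=O)OC)[C@H](CC(=O)OC(C)(C)C)C(=O)OCC=C | intermediate
34 | mono-acid (lower-half C3′-CO2H free, two tert-butyl esters) | C=C1CC[C@H]2C(C)(C)CCC[C@]2(C)[C@H]1CO[C@@H](C(=O)OC)[C@H](CC(=O)OC(C)(C)C)C(=O)OC[C@]1(C)CCC[C@@]2(C)[C@H]1CCC(=C)[C@@H]2CO[C@@H](C(=O)OC)[C@H](CC(=O)OC(C)(C)C)C(=O)O | intermediate
35 | CNP0420141.2 | C=C1CC[C@H]2C(C)(C)CCC[C@]2(C)[C@H]1CO[C@@H](C(=O)OC)[C@H](CC(=O)O)C(=O)OC[C@]1(C)CCC[C@]2(C)[C@@H](CO[C@@H](C(=O)OC)[C@H](CC(=O)O)C(=O)O)C(=C)CC[C@@H]12 | target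

**Totals**

Total step count: 27. Longest linear sequence: 19 steps (steps 9 to 27, from 13 and 14 to 35).

**Steps most likely to fail**

Step 14. Oxygen may be delivered to the wrong face of the isopropenyl group if substrate and ligand are mismatched, or the directed epoxidation may go to the C5=C6 alkene instead. The fallback sets out from 18 and comes back at 20. Addition of 1-ethoxyvinyllithium (ethyl vinyl ether, t-BuLi; CeCl3, THF, −78 °C) to 18 should give the enol ether carbinol F1. Hydrolysis on oxalic acid-doped wet silica gel should give the α-hydroxy methyl ketone F2. Dimethylsulfonium methylide (Me3S+ I−, n-BuLi, THF, −10 °C, 2.2 equiv) should then add to the ketone held in a lithium alkoxide chelate, from the side of C2 rather than C5 (Corey–Chaykovsky epoxidation under chelation control). This should give epoxide 20 with C4 S and involves no alkene epoxidation at all.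

Step 6. The addition may stop at an unfavourable equilibrium or revert on work-up, the exocyclic enone may self-condense, and the basic catalyst may epimerise C3′. The fallback sets out from 6 and 5 and comes back at 11. Dess–Martin oxidation of 6 should give albicanal F3, and silylation of 5 (TMSCl, imidazole, CH2Cl2) the trimethylsilyl ether F4. Reductive etherification of F3 with F4 (Et3SiH, TMSOTf 10 mol%, CH2Cl2, −78 °C) should reduce the mixed oxocarbenium ion directly to ether 11, by-passing 7, 9 and 10.

Step 22. The same equilibrium and retro-addition problems apply to the more valuable half, where excess enone cannot be afforded. The fallback sets out from 29 and comes back at 31. Copper-catalysed conjugate borylation of 29 (B2pin2, CuCl, NaOt-Bu, Xantphos, MeOH, THF) should give the β-boryl ketone F5, and oxidation with NaBO3 the hydroxy ketone F6 (9β-CH2OH after equilibration). Lombardo methylenation should give the homoallylic alcohol F7, and Dess–Martin oxidation the aldehyde F8. Reductive etherification of F8 with the trimethylsilyl ether F4 (Et3SiH, TMSOTf cat., CH2Cl2, −78 °C) should give 31.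

**Further compounds**

F1 | step 14 | enol ether carbinol (3β-OH, 3α-(1-ethoxyvinyl)) | CCOC(=C)[C@]1(O)CC[C@@]2(C)C1=CCCC23OCCO3
F2 | step 14 | α-hydroxy methyl ketone (3β-OH, 3α-acetyl) | CC(=O)[C@]1(O)CC[C@@]2(C)C1=CCCC23OCCO3
F3 | step 6 | albicanal | C=C1CC[C@H]2C(C)(C)CCC[C@]2(C)[C@H]1C=O
F4 | step 6 | 2′-O-trimethylsilyl ether of 5 | C[Si](C)(C)O[C@@H](C(=O)OC)[C@H](CC(=O)OC(C)(C)C)C(=O)OCC=C
F5 | step 22 | β-boryl ketone (C11–Bpin, 8-oxo, 15-OTIPS) | CC(C)[Si](C(C)C)(C(C)C)OC[C@]1(C)CCC[C@@]2(C)[C@H]1CCC(=O)[C@@H]2CB1OC(C)(C)C(C)(C)O1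
F6 | step 22 | 11-hydroxy-8-oxo compound (15-OTIPS) | CC(C)[Si](C(C)C)(C(C)C)OC[C@]1(C)CCC[C@@]2(C)[C@H]1CCC(=O)[C@@H]2CO
F7 | step 22 | 15-O-TIPS-15-hydroxyalbicanol | CC(C)[Si](C(C)C)(C(C)C)OC[C@]1(C)CCC[C@@]2(C)[C@H]1CCC(=C)[C@@H]2CO
F8 | step 22 | 15-O-TIPS-15-hydroxyalbicanal | CC(C)[Si](C(C)C)(C(C)C)OC[C@]1(C)CCC[C@@]2(C)[C@H]1CCC(=C)[C@@H]2C=O
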